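Ring B (O1–C2–C3–O4; ring C on C2, C9 on C3) is disconnected at C2–C3. C2 is benzylic to the oxygen-rich ring C and bound to O1, so hydride loss turns it into an aryloxycarbenium carbon; C3 is alpha to C9 and becomes an enamine carbon once C9 is an aldehyde. One DDQ-driven, amine-catalysed cyclisation therefore forms C2–C3, closes ring B and sets both stereocentres (2,3-trans). Its precursor is an achiral ring A benzoate whose O1 carries the MOM-protected ring C benzyl group and whose O4 carries a CH2CHO arm, built by two etherifications and one alkene cleavage. Reduction, oxidation, Wittig olefination and deprotection finish the target.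

Key step: step 6

Assumption: locants follow the 2,3-dihydro-1,4-benzodioxine numbering O1–C2(ring C)–C3(C9)–O4, which puts the ring A methoxy group at C5 and the ring A carbon substituent at C7.

Step 1
Reactants: 1 3,4-dihydroxy-5-methoxybenzaldehyde (5-hydroxyvanillin)
Product: 2 3-methoxy-4,5-bis(methoxymethoxy)benzaldehyde
Conditions: MOMCl (3 equiv), i-Pr2NEt (4 equiv), CH2Cl2, 0 °C to rt
Reagents that add atoms: chloromethyl methyl ether (MOMCl), COCCl
Why: Double O-alkylation of the two phenols by the reactive α-chloro ether under amine base (MOM ether formation) masks the catechol as acetals that resist base, hydride and DDQ, and leaves the aldehyde free.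

Step 2
Reactants: 2 3-methoxy-4,5-bis(methoxymethoxy)benzaldehyde
Product: 3 [3-methoxy-4,5-bis(methoxymethoxy)phenyl]methanol
Conditions: NaBH4, MeOH, 0 °C
Reagents that add atoms: none
Why: Borohydride reduction of the aryl aldehyde gives the primary benzylic alcohol needed for etherification, and MOM acetals are inert to hydride.

Step 3
Reactants: 4 methyl 3,4-dihydroxy-5-methoxybenzoate; 5 allyl bromide (1.05 equiv)
Product: 6 methyl 3-hydroxy-5-methoxy-4-(prop-2-en-1-yloxy)benzoate
Conditions: Li2CO3 (1.1 equiv), DMF, 45 °C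
Reagents that add atoms: none
Why: Regioselective Williamson ether synthesis, since the hydroxyl para to the ester is the more acidic phenol and is the one deprotonated by the weak base Li2CO3, so one equivalent of 5 should alkylate O4 only.

Step 4
Reactants: 6 methyl 3-hydroxy-5-methoxy-4-(prop-2-en-1-yloxy)benzoate; 3 [3-methoxy-4,5-bis(methoxymethoxy)phenyl]methanol
Product: 7 methyl 3-methoxy-5-{[3-methoxy-4,5-bis(methoxymethoxy)benzyl]oxy}-4-(prop-2-en-1-yloxy)benzoate
Conditions: PPh3, DIAD, THF, 0 °C to rt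
Reagents that add atoms: none
Why: Mitsunobu etherification joins the remaining phenol (O1) to the primary benzylic alcohol under neutral conditions that spare the ester, the allyl ether and the MOM acetals, and it avoids an electron-rich benzyl halide.

Step 5
Reactants: 7 methyl 3-methoxy-5-{[3-methoxy-4,5-bis(methoxymethoxy)benzyl]oxy}-4-(prop-2-en-1-yloxy)benzoate
Product: 8 methyl 3-methoxy-5-{[3-methoxy-4,5-bis(methoxymethoxy)benzyl]oxy}-4-(2-oxoethoxy)benzoate
Conditions: OsO4 (2 mol%), NaIO4 (4 equiv), 2,6-lutidine, dioxane/H2O (3:1), rt; dried by toluene azeotrope and used at once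
Reagents that add atoms: sodium periodate NaIO4, [Na+].[O-]I(=O)(=O)=O (terminal oxidant that supplies the new carbonyl oxygen through OsO4)
Why: Lemieux–Johnson oxidation (catalytic dihydroxylation with periodate cleavage in the same pot) cuts the only C=C bond to unmask the O4-bound acetaldehyde, while 2,6-lutidine buffers the medium so that the MOM acetals persist.

Step 6
Reactants: 8 methyl 3-methoxy-5-{[3-methoxy-4,5-bis(methoxymethoxy)benzyl]oxy}-4-(2-oxoethoxy)benzoate
Product: 11 methyl (2R,3R)-3-(hydroxymethyl)-5-methoxy-2-[3-methoxy-4,5-bis(methoxymethoxy)phenyl]-2,3-dihydro-1,4-benzodioxine-7-carboxylate, via C2 oxocarbenium DDQH ion pair 9 (not isolated), via trans-benzodioxane C9 aldehyde 10 (not isolated)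
Conditions: DDQ (1.05 equiv), anhydrous CH2Cl2 (0.02 M), 0 °C until the DDQ is spent; then (2R,5R)-5-benzyl-2-tert-butyl-3-methylimidazolidin-4-one·CF3CO2H (20 mol%), −30 °C; then MeOH, NaBH4, −30 to 0 °C
Reagents that add atoms: none
Why: Proposed new method: DDQ abstracts hydride from the O1–CH2–ring C methylene of 8, the only C–H position activated both by an oxygen and by the electron-rich ring C (para alkoxy oxygen), to give the aryloxycarbenium ion O1=C2 stored as ion pair 9; the amine salt is added only after the DDQ is spent, condenses with the C9 aldehyde to an E-enamine nucleophilic at C3, and C3 attacks C2, after which the iminium is hydrolysed by the water released in the condensation and NaBH4 reduces aldehyde 10 before it can epimerise at C3 or lose O1 by retro-oxa-Michael opening. The closest known reaction types are the intermolecular DDQ-mediated oxidative α-alkylation of aldehydes at benzylic C–H bonds under imidazolidinone enamine catalysis and the DDQ-triggered cyclisation of benzylic ethers onto tethered enol-type nucleophiles, neither of which has been used to close a 1,4-benzodioxane ring. Ring B closes in a 6-endo-trig mode with respect to the C2=O1 bond while the enamine C3=C9 bond stays exocyclic, which lets the C3 π-lobe reach C2 in a chair-like array. C3 is set by the catalyst: the (2R,5R) enantiomer holds the E-enamine away from its tert-butyl group and blocks one face with its benzyl group, so C2 should bond to the open Si face of C3 (O4 > C9 > H) and give 3S in 10, which is named 3R in 11 only because C9 drops in CIP rank on reduction. C2 is set by the ring: the E-oxocarbenium places ring C pseudo-equatorial opposite the pseudo-equatorial C9 arm, giving the 2,3-trans (2R) relationship, which is also the more stable one. The step needs hydride abstraction at C2–H ahead of oxidation of the enamine, and capture of the cation by C3 ahead of capture by water or by a second molecule; the staged addition, the ester-deactivated ring A, the anhydrous dilute solution and the six-membered tether should secure this.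

Step 7
Reactants: 11 methyl (2R,3R)-3-(hydroxymethyl)-5-methoxy-2-[3-methoxy-4,5-bis(methoxymethoxy)phenyl]-2,3-dihydro-1,4-benzodioxine-7-carboxylate
Product: 12 [(2R,3R)-5-methoxy-2-[3-methoxy-4,5-bis(methoxymethoxy)phenyl]-2,3-dihydro-1,4-benzodioxine-3,7-diyl]dimethanol
Conditions: i-Bu2AlH (4 equiv), CH2Cl2, −78 to 0 °C; aq. potassium sodium tartrate
Reagents that add atoms: none
Why: Aluminium hydride reduction takes the aryl ester through to the benzylic alcohol, the free C9 hydroxyl only consumes one hydride equivalent, and neither stereocentre carries an acidic hydrogen any longer.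

Step 8
Reactants: 12 [(2R,3R)-5-methoxy-2-[3-methoxy-4,5-bis(methoxymethoxy)phenyl]-2,3-dihydro-1,4-benzodioxine-3,7-diyl]dimethanol
Product: 13 (2R,3R)-3-(hydroxymethyl)-5-methoxy-2-[3-methoxy-4,5-bis(methoxymethoxy)phenyl]-2,3-dihydro-1,4-benzodioxine-7-carbaldehyde
Conditions: activated MnO2 (15 equiv), CH2Cl2, rt
Reagents that add atoms: none
Why: Chemoselective MnO2 oxidation converts only the benzylic alcohol into the aldehyde, so the saturated C9 primary alcohol needs no protection.

Step 9
Reactants: 13 (2R,3R)-3-(hydroxymethyl)-5-methoxy-2-[3-methoxy-4,5-bis(methoxymethoxy)phenyl]-2,3-dihydro-1,4-benzodioxine-7-carbaldehyde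
Product: 14 (E)-3-{(2R,3R)-3-(hydroxymethyl)-5-methoxy-2-[3-methoxy-4,5-bis(methoxymethoxy)phenyl]-2,3-dihydro-1,4-benzodioxin-7-yl}prop-2-enal
Conditions: Ph3P=CHCHO (1.3 equiv), toluene, 80 °C
Reagents that add atoms: (triphenylphosphoranylidene)acetaldehyde, O=CC=P(c1ccccc1)(c1ccccc1)c1ccccc1
Why: Wittig olefination with the stabilised formyl ylide should give the (E)-enal, the non-basic ylide tolerates the free C9 hydroxyl, and a small excess stopped at full conversion limits a second homologation.

Step 10
Reactants: 14 (E)-3-{(2R,3R)-3-(hydroxymethyl)-5-methoxy-2-[3-methoxy-4,5-bis(methoxymethoxy)phenyl]-2,3-dihydro-1,4-benzodioxin-7-yl}prop-2-enal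
Product: 15 (E)-3-[(2R,3R)-2-(3,4-dihydroxy-5-methoxyphenyl)-3-(hydroxymethyl)-5-methoxy-2,3-dihydro-1,4-benzodioxin-7-yl]prop-2-enal
Conditions: 3 M aq. HCl, THF/i-PrOH (1:1), 45 °C, argon
Reagents that add atoms: none
Why: Acid-catalysed acetal hydrolysis removes both MOM groups and frees the ring C catechol, while the far less basic aryl alkyl ethers of ring B, the enal in the aqueous medium and the two non-enolisable stereocentres should persist.

Compound list
1 | 3,4-dihydroxy-5-methoxybenzaldehyde (5-hydroxyvanillin) | COc1cc(C=O)cc(O)c1O | starting material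
2 | 3-methoxy-4,5-bis(methoxymethoxy)benzaldehyde | COCOc1cc(C=O)cc(OC)c1OCOC | intermediate
3 | [3-methoxy-4,5-bis(methoxymethoxy)phenyl]methanol | COCOc1cc(CO)cc(OC)c1OCOC | intermediate
4 | methyl 3,4-dihydroxy-5-methoxybenzoate | COC(=O)c1cc(O)c(O)c(OC)c1 | starting material
5 | allyl bromide (3-bromoprop-1-ene) | C=CCBr | starting material
6 | methyl 3-hydroxy-5-methoxy-4-(prop-2-en-1-yloxy)benzoate | COC(=O)c1cc(O)c(OCC=C)c(OC)c1 | intermediate
7 | methyl 3-methoxy-5-{[3-methoxy-4,5-bis(methoxymethoxy)benzyl]oxy}-4-(prop-2-en-1-yloxy)benzoate | COC(=O)c1cc(OC)c(OCC=C)c(OCc2cc(OC)c(OCOC)c(OCOC)c2)c1 | intermediate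
8 | methyl 3-methoxy-5-{[3-methoxy-4,5-bis(methoxymethoxy)benzyl]oxy}-4-(2-oxoethoxy)benzoate | COC(=O)c1cc(OC)c(OCC=O)c(OCc2cc(OC)c(OCOC)c(OCOC)c2)c1 | intermediate
9 | C2 oxocarbenium ion of 8 as its DDQH ion pair | COC(=O)c1cc(OC)c(OCC=O)c([O+]=Cc2cc(OC)c(OCOC)c(OCOC)c2)c1.[O-]c1c(Cl)c(Cl)c(O)c(C#N)c1C#N | intermediate
10 | methyl (2R,3S)-3-formyl-5-methoxy-2-[3-methoxy-4,5-bis(methoxymethoxy)phenyl]-2,3-dihydro-1,4-benzodioxine-7-carboxylate | COc1cc([C@H]2Oc3cc(C(=O)OC)cc(OC)c3O[C@@H]2C=O)cc(OCOC)c1OCOC | intermediate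
11 | methyl (2R,3R)-3-(hydroxymethyl)-5-methoxy-2-[3-methoxy-4,5-bis(methoxymethoxy)phenyl]-2,3-dihydro-1,4-benzodioxine-7-carboxylate | COc1cc([C@H]2Oc3cc(C(=O)OC)cc(OC)c3O[C@@H]2CO)cc(OCOC)c1OCOC | intermediate
12 | [(2R,3R)-5-methoxy-2-[3-methoxy-4,5-bis(methoxymethoxy)phenyl]-2,3-dihydro-1,4-benzodioxine-3,7-diyl]dimethanol | COc1cc([C@H]2Oc3cc(CO)cc(OC)c3O[C@@H]2CO)cc(OCOC)c1OCOC | intermediate
13 | (2R,3R)-3-(hydroxymethyl)-5-methoxy-2-[3-methoxy-4,5-bis(methoxymethoxy)phenyl]-2,3-dihydro-1,4-benzodioxine-7-carbaldehyde | COc1cc([C@H]2Oc3cc(C=O)cc(OC)c3O[C@@H]2CO)cc(OCOC)c1OCOC | intermediate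
14 | (E)-3-{(2R,3R)-3-(hydroxymethyl)-5-methoxy-2-[3-methoxy-4,5-bis(methoxymethoxy)phenyl]-2,3-dihydro-1,4-benzodioxin-7-yl}prop-2-enal | COc1cc([C@H]2Oc3cc(/C=C/C=O)cc(OC)c3O[C@@H]2CO)cc(OCOC)c1OCOC | intermediate
15 | (E)-3-[(2R,3R)-2-(3,4-dihydroxy-5-methoxyphenyl)-3-(hydroxymethyl)-5-methoxy-2,3-dihydro-1,4-benzodioxin-7-yl]prop-2-enal | COc1cc([C@H]2Oc3cc(/C=C/C=O)cc(OC)c3O[C@@H]2CO)cc(O)c1O | target

Total step count: 10 (the reduction in the same flask is part of step 6).
Longest linear sequence: 9 steps (1 → 2 → 3 → 7 → 8 → 11 → 12 → 13 → 14 → 15; steps 1, 2, 4, 5, 6, 7, 8, 9, 10).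

Steps most likely to fail

Step 6. DDQ may oxidise the enamine or the amine if any oxidant is left when the catalyst is added. The cation may be captured by water or by a second molecule, which amounts to oxidative debenzylation or oligomerisation. The catalyst may also discriminate the two faces of C3 poorly. The fallback uses known chemistry, sets out from 2 and 6 and returns at 11. Horner–Wadsworth–Emmons olefination of 2 with triethyl phosphonoacetate (LiCl, DBU, MeCN) should give the ring C ethyl (E)-cinnamate F1, which i-Bu2AlH reduces to the (E)-cinnamyl alcohol F2. Sharpless asymmetric epoxidation (Ti(Oi-Pr)4, L-(+)-diisopropyl tartrate, t-BuOOH, 4 Å sieves, CH2Cl2, −20 °C) should set both centres in the (2S,3S)-epoxy alcohol F3. The aryloxide of 6 (Cs2CO3, DMF, 70 °C) should open F3 at the benzylic carbon with inversion, forming the O1–C2 bond in the (1R,2S)-diol F4. Selective sulfonylation of the primary hydroxyl (TsCl, Bu2SnO cat., Et3N) gives the primary tosylate F5, and K2CO3 in MeOH closes the terminal epoxide F6 with retention at the carbinol carbon. Pd(PPh3)4 with K2CO3 in MeOH then cleaves the allyl ether to the phenol F7 (not isolated), whose phenoxide opens the epoxide at its internal carbon (6-exo-tet, inversion) and closes ring B as 11.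

Step 9. The product enal can compete with the electron-rich aryl aldehyde for the ylide, so a second homologation to the dienal or incomplete conversion may result. The fallback sets out from 13 and returns at 14. Horner–Wadsworth–Emmons olefination with triethyl phosphonoacetate (LiCl, DBU, MeCN) should give the ethyl (E)-propenoate F8. i-Bu2AlH at −78 °C reduces it to the (E)-allylic alcohol F9, and MnO2 oxidises only the allylic alcohol to give 14.

Step 10. Acid may add water or alcohol across the enal, or ionise the C2–O1 bond once the para hydroxyl of ring C is free, which would erode the trans relationship. The fallback sets out from 13 and returns at 15. The MOM acetals are hydrolysed at the aryl aldehyde stage under the conditions of step 10 to give the free catechol aldehyde F10. The Wittig olefination of step 9 is then run on F10, since the stabilised ylide is too weakly basic to be quenched by phenols, so the enal never meets acid.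

Further compounds
F1 | step 6 | ethyl (E)-3-[3-methoxy-4,5-bis(methoxymethoxy)phenyl]prop-2-enoate | CCOC(=O)/C=C/c1cc(OC)c(OCOC)c(OCOC)c1
F2 | step 6 | (E)-3-[3-methoxy-4,5-bis(methoxymethoxy)phenyl]prop-2-en-1-ol | OC/C=C/c1cc(OC)c(OCOC)c(OCOC)c1
F3 | step 6 | [(2S,3S)-3-[3-methoxy-4,5-bis(methoxymethoxy)phenyl]oxiran-2-yl]methanol | OC[C@@H]1O[C@H]1c2cc(OC)c(OCOC)c(OCOC)c2
F4 | step 6 | methyl 3-{[(1R,2S)-2,3-dihydroxy-1-[3-methoxy-4,5-bis(methoxymethoxy)phenyl]propyl]oxy}-5-methoxy-4-(prop-2-en-1-yloxy)benzoate | COC(=O)c1cc(OC)c(OCC=C)c(O[C@@H]([C@@H](O)CO)c2cc(OC)c(OCOC)c(OCOC)c2)c1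
F5 | step 6 | methyl 3-{[(1R,2S)-2-hydroxy-1-[3-methoxy-4,5-bis(methoxymethoxy)phenyl]-3-(tosyloxy)propyl]oxy}-5-methoxy-4-(prop-2-en-1-yloxy)benzoate | COC(=O)c1cc(OC)c(OCC=C)c(O[C@@H]([C@@H](O)COS(=O)(=O)c2ccc(C)cc2)c2cc(OC)c(OCOC)c(OCOC)c2)c1
F6 | step 6 | methyl 3-methoxy-5-{(R)-[3-methoxy-4,5-bis(methoxymethoxy)phenyl][(2S)-oxiran-2-yl]methoxy}-4-(prop-2-en-1-yloxy)benzoate | COC(=O)c1cc(OC)c(OCC=C)c(O[C@@H]([C@@H]2CO2)c2cc(OC)c(OCOC)c(OCOC)c2)c1
F7 | step 6 | methyl 4-hydroxy-3-methoxy-5-{(R)-[3-methoxy-4,5-bis(methoxymethoxy)phenyl][(2S)-oxiran-2-yl]methoxy}benzoate | COC(=O)c1cc(OC)c(O)c(O[C@@H]([C@@H]2CO2)c2cc(OC)c(OCOC)c(OCOC)c2)c1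
F8 | step 9 | ethyl (E)-3-{(2R,3R)-3-(hydroxymethyl)-5-methoxy-2-[3-methoxy-4,5-bis(methoxymethoxy)phenyl]-2,3-dihydro-1,4-benzodioxin-7-yl}prop-2-enoate | COc1cc([C@H]2Oc3cc(/C=C/C(=O)OCC)cc(OC)c3O[C@@H]2CO)cc(OCOC)c1OCOC
F9 | step 9 | (E)-3-{(2R,3R)-3-(hydroxymethyl)-5-methoxy-2-[3-methoxy-4,5-bis(methoxymethoxy)phenyl]-2,3-dihydro-1,4-benzodioxin-7-yl}prop-2-en-1-ol | COc1cc([C@H]2Oc3cc(/C=C/CO)cc(OC)c3O[C@@H]2CO)cc(OCOC)c1OCOC
F10 | step 10 | (2R,3R)-2-(3,4-dihydroxy-5-methoxyphenyl)-3-(hydroxymethyl)-5-methoxy-2,3-dihydro-1,4-benzodioxine-7-carbaldehyde | COc1cc([C@H]2Oc3cc(C=O)cc(OC)c3O[C@@H]2CO)cc(O)c1O
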